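Ring C is cut at C8a–O1, C4a–C4 and O1–C2. The route exploits the fact that ring A holds O1 and the C4 carbonyl on adjacent carbons C8a and C4a, bracketed by oxygen at C8 and C5. This is the imprint of a C4a–C8a aryne. Fluoride unmasks that aryne, which inserts into the carboxyl C–O bond of 3-(2,4-dimethoxyphenyl)propiolic acid. The phenoxide ynone so formed closes ring C in the same flask. The precursor is an ortho-silylaryl triflate (SiMe3 on C8a, OTf on C4a) whose C5 oxygen is tosylated. Tosyloxy is a stronger director than the C8 methoxy group yet, unlike a triflate, a poor leaving group from the C4a anion.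

Key step: step 7

Remark on the chemistry: flavone numbering (O1 to C8a) is applied to the ring A carbons from the precursor stage onwards. The bromoaldehyde, the aryl iodide and propiolic acid are taken to be commercial.

Step 1
Reactants: 1 2-bromo-3,4-dimethoxybenzaldehyde
Product: 3 2-bromo-3,4-dimethoxyphenol, via aryl formate 2 (not isolated)
Conditions: mCPBA, CH2Cl2, 0 °C to rt; then K2CO3 (cat.), MeOH, rt
Reagents that add atoms: mCPBA, O=C(OO)c1cccc(Cl)c1
Why: Baeyer–Villiger oxidation, in which the aryl group made electron-rich by its para methoxy group migrates in the peracid adduct, and mild methanolysis of formate 2 leaves the aryl bromide and the ethers untouched.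

Step 2
Reactants: 3 2-bromo-3,4-dimethoxyphenol
Product: 5 3-bromo-4,5-dimethoxybenzene-1,2-diol, via bromoquinone 4 (not isolated)
Conditions: IBX, DMF, rt; then aq. Na2S2O4, EtOAc, rt
Reagents that add atoms: IBX, O=C1OI(=O)(O)c2ccccc12
Why: IBX ortho-oxygenation of a phenol delivers oxygen inside the aryloxy-iodane to the only free ortho carbon (the other bears bromine), dithionite reduces the donor-stabilised quinone 4 at once, and because bromine is already in place no easily oxidised catechol has to be halogenated.

Step 3
Reactants: 5 3-bromo-4,5-dimethoxybenzene-1,2-diol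
Product: 9 4,5-dimethoxy-3-(trimethylsilyl)benzene-1,2-diol, via bis(silyl ether) 6 (not isolated), via aryllithium 7 (not isolated), via lithium phenoxide 8 (not isolated)
Conditions: HMDS, THF, 65 °C, then evaporate; n-BuLi, THF, −78 °C; AcOH, MeOH, −78 °C to rt (Ar)
Reagents that add atoms: HMDS, C[Si](C)(C)N[Si](C)(C)C
Why: Retro-Brook (1,3 O-to-C silyl) rearrangement, in which bromine–lithium exchange outruns attack at silicon at −78 °C, aryllithium 7 takes the silyl group from the neighbouring oxygen, and buffered methanolysis removes the remaining O-silyl group without protodesilylation at carbon.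

Step 4
Reactants: 9 4,5-dimethoxy-3-(trimethylsilyl)benzene-1,2-diol
Product: 10 2-hydroxy-4,5-dimethoxy-3-(trimethylsilyl)phenyl 4-methylbenzenesulfonate
Conditions: TsCl (1.0 equiv), Et3N, CH2Cl2, −20 to 0 °C (Ar)
Reagents that add atoms: TsCl, Cc1ccc(cc1)S(=O)(=O)Cl
Why: Site-selective O-sulfonylation under steric control, since the hydroxyl beside C–SiMe3 is shielded and one equivalent of TsCl should react at the open hydroxyl, which is the future C5 oxygen.

Step 5
Reactants: 10 2-hydroxy-4,5-dimethoxy-3-(trimethylsilyl)phenyl 4-methylbenzenesulfonate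
Product: 11 4,5-dimethoxy-2-(trifluoromethylsulfonyloxy)-3-(trimethylsilyl)phenyl 4-methylbenzenesulfonate
Conditions: Tf2O, pyridine, CH2Cl2, 0 °C
Reagents that add atoms: Tf2O, O=S(=O)(OS(=O)(=O)C(F)(F)F)C(F)(F)F
Why: Standard O-triflation of an ortho-silylphenol, for which the small and very reactive anhydride reaches the hindered oxygen and pyridine does not attack silicon, so no aryne is released early.

Step 6
Reactants: 12 1-iodo-2,4-dimethoxybenzene; 13 propiolic acid
Product: 14 3-(2,4-dimethoxyphenyl)propiolic acid
Conditions: Pd(PPh3)2Cl2 (5 mol %), 1,4-bis(diphenylphosphino)butane (10 mol %), DBU, DMSO, rt; then cold 1 M HCl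
Reagents that add atoms: none
Why: Copper-free Sonogashira-type coupling of propiolic acid with an aryl iodide, where leaving out copper and working at room temperature holds back decarboxylation of the product carboxylate.

Step 7
Reactants: 11 4,5-dimethoxy-2-(trifluoromethylsulfonyloxy)-3-(trimethylsilyl)phenyl 4-methylbenzenesulfonate; 14 3-(2,4-dimethoxyphenyl)propiolic acid
Product: 17 2-(2,4-dimethoxyphenyl)-7,8-dimethoxy-4-oxo-4H-chromen-5-yl 4-methylbenzenesulfonate, via aryne 15 (not isolated), via phenoxide ynone 16 (not isolated)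
Conditions: CsF (4 equiv), THF, 125 °C, sealed tube (11 in slight excess)
Reagents that add atoms: none
Why: Fluoride attacks the SiMe3 group on C8a and the C4a triflate, the only leaving group ortho to silicon, departs to give aryne 15; the caesium carboxylate of 14 adds through oxygen at C8a, and the C4a aryl anion attacks the ester carbonyl through a four-membered alkoxide that opens to phenoxide ynone 16, so that C8a–O1 and C4a–C4 arise from one insertion. The closest known reaction type is the fluoride-induced insertion of arynes into the C–O bond of carboxylic acids in hot THF, which gives ortho-hydroxyaryl ketones and, from arylpropiolic acids, flavones. Ring C then closes by 6-endo-dig oxa-Michael addition of the C8a phenoxide to the alkyne carbon that becomes C2 (O1–C2), the aprotic medium favouring this mode over 5-exo-dig closure to an aurone, and the acid proton ends up on C3. No stereocentre is formed. The selectivity needed is addition of the carboxylate at C8a and not at C4a: the C5 tosyloxy group is a stronger sigma acceptor and much larger than the C8 methoxy group, so it should polarise the aryne towards attack meta to itself and place the developing charge on C4a next to the sulfonate. The C4a anion must also be acylated faster than it is protonated or expels the C5 oxygen substituent, which the high temperature, the low concentration of free acid over sparingly soluble CsF and the poor nucleofugality of tosylate are meant to secure.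

Step 8
Reactants: 17 2-(2,4-dimethoxyphenyl)-7,8-dimethoxy-4-oxo-4H-chromen-5-yl 4-methylbenzenesulfonate
Product: 19 2-(2,4-dimethoxyphenyl)-3-hydroxy-7,8-dimethoxy-4-oxo-4H-chromen-5-yl 4-methylbenzenesulfonate, via flavone epoxide 18 (not isolated)
Conditions: DMDO (acetone solution), CH2Cl2, 0 °C to rt; then p-TsOH·H2O (cat.), CH2Cl2, rt
Reagents that add atoms: DMDO, CC1(C)OO1
Why: Dioxirane epoxidation of the C2–C3 enol-ether bond of a flavone, followed by acid-promoted opening at C2 and loss of the C3 proton, is an established flavone-to-flavonol sequence; the two stereocentres of racemic cis-fused 18 vanish on aromatisation, and the tosylate shields ring A from over-oxidation.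

Step 9
Reactants: 19 2-(2,4-dimethoxyphenyl)-3-hydroxy-7,8-dimethoxy-4-oxo-4H-chromen-5-yl 4-methylbenzenesulfonate
Product: 20 2-(2,4-dimethoxyphenyl)-3,7,8-trimethoxy-4-oxo-4H-chromen-5-yl 4-methylbenzenesulfonate
Conditions: MeI, K2CO3, acetone, 40 °C
Reagents that add atoms: MeI, CI
Why: Williamson O-methylation of the acidic enolic 3-OH, the only free hydroxyl because the C5 oxygen is still blocked as its tosylate.

Step 10
Reactants: 20 2-(2,4-dimethoxyphenyl)-3,7,8-trimethoxy-4-oxo-4H-chromen-5-yl 4-methylbenzenesulfonate
Product: 21 5-hydroxy-3,7,8,2',4'-pentamethoxyflavone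
Conditions: KOH, 1,4-dioxane–H2O, rt to 50 °C; then 1 M HCl
Reagents that add atoms: none
Why: Saponification of an aryl sulfonate by hydroxide attack at sulfur is eased here by the acyl-stabilised C5 phenoxide leaving group, the methyl ethers are inert, and acidification recloses any ring-opened diketone and sets up the C5–OH to C4=O hydrogen bond.

Compound list
1 | 2-bromo-3,4-dimethoxybenzaldehyde | O=Cc1ccc(OC)c(OC)c1Br | starting material
2 | 2-bromo-3,4-dimethoxyphenyl formate (not isolated) | O=COc1ccc(OC)c(OC)c1Br | intermediate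
3 | 2-bromo-3,4-dimethoxyphenol | Oc1ccc(OC)c(OC)c1Br | intermediate
4 | 3-bromo-4,5-dimethoxy-1,2-benzoquinone (not isolated) | O=C1C=C(OC)C(OC)=C(Br)C1=O | intermediate
5 | 3-bromo-4,5-dimethoxybenzene-1,2-diol | Oc1cc(OC)c(OC)c(Br)c1O | intermediate
6 | 3-bromo-4,5-dimethoxy-1,2-bis(trimethylsilyloxy)benzene (not isolated) | C[Si](C)(C)Oc1cc(OC)c(OC)c(Br)c1O[Si](C)(C)C | intermediate
7 | [2,3-dimethoxy-5,6-bis(trimethylsilyloxy)phenyl]lithium (not isolated) | C[Si](C)(C)Oc1cc(OC)c(OC)c([Li])c1O[Si](C)(C)C | intermediate
8 | lithium 3,4-dimethoxy-2-(trimethylsilyl)-6-(trimethylsilyloxy)phenoxide (not isolated) | [Li+].[O-]c1c(O[Si](C)(C)C)cc(OC)c(OC)c1[Si](C)(C)C | intermediate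
9 | 4,5-dimethoxy-3-(trimethylsilyl)benzene-1,2-diol | Oc1cc(OC)c(OC)c([Si](C)(C)C)c1O | intermediate
10 | 2-hydroxy-4,5-dimethoxy-3-(trimethylsilyl)phenyl 4-methylbenzenesulfonate | Cc1ccc(cc1)S(=O)(=O)Oc1cc(OC)c(OC)c([Si](C)(C)C)c1O | intermediate
11 | 4,5-dimethoxy-2-(trifluoromethylsulfonyloxy)-3-(trimethylsilyl)phenyl 4-methylbenzenesulfonate (aryne precursor: OTs on C5, OTf on C4a, SiMe3 on C8a) | Cc1ccc(cc1)S(=O)(=O)Oc1cc(OC)c(OC)c([Si](C)(C)C)c1OS(=O)(=O)C(F)(F)F | intermediate
12 | 1-iodo-2,4-dimethoxybenzene | COc1ccc(I)c(OC)c1 | starting material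
13 | propiolic acid | C#CC(=O)O | starting material
14 | 3-(2,4-dimethoxyphenyl)propiolic acid | COc1ccc(C#CC(=O)O)c(OC)c1 | intermediate
15 | 3,4-dimethoxy-6-(tosyloxy)benzyne, the C4a–C8a aryne (not isolated) | COC1=C(OC)C#CC(OS(=O)(=O)c2ccc(C)cc2)=C1 | intermediate
16 | caesium 2-[3-(2,4-dimethoxyphenyl)propioloyl]-5,6-dimethoxy-3-(tosyloxy)phenoxide (not isolated) | [Cs+].COc1ccc(C#CC(=O)c2c([O-])c(OC)c(OC)cc2OS(=O)(=O)c2ccc(C)cc2)c(OC)c1 | intermediate
17 | 2-(2,4-dimethoxyphenyl)-7,8-dimethoxy-4-oxo-4H-chromen-5-yl 4-methylbenzenesulfonate | COc1ccc(-c2cc(=O)c3c(OS(=O)(=O)c4ccc(C)cc4)cc(OC)c(OC)c3o2)c(OC)c1 | intermediate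
18 | 1a-(2,4-dimethoxyphenyl)-3,4-dimethoxy-7-oxo-1a,7a-dihydro-7H-oxireno[b]chromen-6-yl 4-methylbenzenesulfonate, the 2,3-epoxide of 17 (racemic, cis-fused, one enantiomer drawn, not isolated) | COc1ccc([C@]23O[C@H]2C(=O)c2c(OS(=O)(=O)c4ccc(C)cc4)cc(OC)c(OC)c2O3)c(OC)c1 | intermediate
19 | 2-(2,4-dimethoxyphenyl)-3-hydroxy-7,8-dimethoxy-4-oxo-4H-chromen-5-yl 4-methylbenzenesulfonate | COc1ccc(-c2oc3c(OC)c(OC)cc(OS(=O)(=O)c4ccc(C)cc4)c3c(=O)c2O)c(OC)c1 | intermediate
20 | 2-(2,4-dimethoxyphenyl)-3,7,8-trimethoxy-4-oxo-4H-chromen-5-yl 4-methylbenzenesulfonate | COc1ccc(-c2oc3c(OC)c(OC)cc(OS(=O)(=O)c4ccc(C)cc4)c3c(=O)c2OC)c(OC)c1 | intermediate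
21 | 5-hydroxy-3,7,8,2',4'-pentamethoxyflavone | COc1ccc(-c2oc3c(OC)c(OC)cc(O)c3c(=O)c2OC)c(OC)c1 | target

Total step count: 10. Longest linear sequence: 9 (steps 1 to 5, then 7 to 10). Step 6 runs in parallel.

Steps most likely to fail

Step 7. Four processes threaten it:
- The two flanking oxygen groups polarise the aryne in opposite senses, so the carboxylate may add at C4a as well as at C8a.
- The C4a anion may be protonated to the plain aryl ester.
- The C4a anion may expel the C5 sulfonate.
- The propiolate may decarboxylate at 125 °C.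

The fallback gives up the aryne and builds ring C on a ring A that already carries the C4a acyl group. It sets out from 12. Coupling 12 under CO (Pd(OAc)2, 1,4-bis(diphenylphosphino)butane, DBU, DMF, 120 °C) with commercial 2-hydroxy-3,4,6-trimethoxyacetophenone (CC(=O)c1c(O)c(OC)c(OC)cc1OC) is a known carbonylative flavone annulation. It runs through O-aroylation, Baker–Venkataraman acyl shift and cyclodehydration, and should give 5,7,8,2',4'-pentamethoxyflavone F1. BCl3 in CH2Cl2 at −78 to 0 °C, chelated to the C4 carbonyl, should cleave only the C5 methyl ether to 5-hydroxy-7,8,2',4'-tetramethoxyflavone F2. Tosylation (TsCl, K2CO3, acetone, reflux) brings the material back to the route at 17.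

Step 8. Epoxidation of the C2–C3 bond, which the C5 sulfonate makes electron-poor, may be slow enough for excess dioxirane to oxidise the dimethoxyarene rings. The epoxide may also open along other paths. The fallback replaces electrophilic oxidation by deprotonation. It sets out from 17. LiN(i-Pr)2 is added at −78 °C to a THF solution of 17 and B(Oi-Pr)3, so that the C3 carbanion is trapped as it forms and never meets the sulfonate. This should give lithium triisopropoxy[2-(2,4-dimethoxyphenyl)-7,8-dimethoxy-4-oxo-5-(tosyloxy)-4H-chromen-3-yl]borate F3. Oxidation in the same flask with H2O2 and AcOH returns to the route at 19.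

Step 4. Sulfonylation may spill over to the hindered oxygen or to both oxygens, and the electron-rich catechol may be oxidised by air in the presence of amine. The fallback lets the silyl shift itself tell the two oxygens apart. It sets out from 5, which is silylated and lithiated as in step 3. Phenoxide 8 is then not protonated but trapped at −78 °C with Tf2O, before any oxygen-to-oxygen silyl shift can level the difference. This should give 3,4-dimethoxy-2-(trimethylsilyl)-6-(trimethylsilyloxy)phenyl trifluoromethanesulfonate F4. AcOH in MeOH frees 6-hydroxy-3,4-dimethoxy-2-(trimethylsilyl)phenyl trifluoromethanesulfonate F5. TsCl and Et3N in CH2Cl2 return to the route at 11, bypassing 9 and 10.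

Further compounds
F1 | step 7 | 5,7,8,2',4'-pentamethoxyflavone | COc1ccc(-c2cc(=O)c3c(OC)cc(OC)c(OC)c3o2)c(OC)c1
F2 | step 7 | 5-hydroxy-7,8,2',4'-tetramethoxyflavone | COc1ccc(-c2cc(=O)c3c(O)cc(OC)c(OC)c3o2)c(OC)c1
F3 | step 8 | lithium triisopropoxy[2-(2,4-dimethoxyphenyl)-7,8-dimethoxy-4-oxo-5-(tosyloxy)-4H-chromen-3-yl]borate | [Li+].CC(C)O[B-](OC(C)C)(OC(C)C)c1c(-c2ccc(OC)cc2OC)oc2c(OC)c(OC)cc(OS(=O)(=O)c3ccc(C)cc3)c2c1=O
F4 | step 4 | 3,4-dimethoxy-2-(trimethylsilyl)-6-(trimethylsilyloxy)phenyl trifluoromethanesulfonate | C[Si](C)(C)Oc1cc(OC)c(OC)c([Si](C)(C)C)c1OS(=O)(=O)C(F)(F)F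
F5 | step 4 | 6-hydroxy-3,4-dimethoxy-2-(trimethylsilyl)phenyl trifluoromethanesulfonate | Oc1cc(OC)c(OC)c([Si](C)(C)C)c1OS(=O)(=O)C(F)(F)F
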